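The readings were generated by integration for an exercise, noise included.

**Early readings.** The early readings show left-handed product climbing while right-handed product lies near its scatter of 0.3 percentage points. I take the excess as the difference of the two products over their sum, so one ratio carries it.

| setting | Monday's | Tuesday's | Sunday's | zeta | gamma |
|---|---|---|---|---|---|
| left-handed substrate | 0.22 M | 0.22 M | 0.22 M | 0.22 M | 0.22 M |
| right-handed substrate | 0.22 M | 0.22 M | 0.22 M | 0.22 M | 0.22 M |
| partner | 0.60 equiv | 0.60 equiv | 0.90 equiv | 0.600 equiv | 0.600 equiv |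
| free catalyst | 1 mol% | 1.5 mol% | 2 mol% | 2 mol% | 2 mol% |
| temperature | −18 °C | −1 °C | −18 °C | −25 °C | 5 °C |
| remark | run made earlier | run made earlier | run made earlier |  |  |
| time |  |  |  | 1.5 h | 1.5 h |

| run | time / min | left-handed product / % | right-handed product / % |
|---|---|---|---|
| Monday's | 15.0 | 1.4 | 0 |
| Monday's | 30.0 | 1.4 | 0 |
| Monday's | 40.0 | 2.0 | 0 |
| Monday's | 60.0 | 2.7 | 0.2 |
| Monday's | 80.0 | 3.9 | 0 |
| Tuesday's | 5.00 | 1.2 | 0 |
| Tuesday's | 10.0 | 2.0 | 0.6 |
| Tuesday's | 12.0 | 2.4 | 0.3 |
| Tuesday's | 20.0 | 3.2 | 0 |
| Tuesday's | 25.0 | 4.3 | 0 |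
| Sunday's | 6.00 | 0.7 | 0.1 |
| Sunday's | 20.0 | 2.2 | 0.3 |
| Sunday's | 30.0 | 4.0 | 0 |
| Sunday's | 50.0 | 5.8 | 0.8 |
| Sunday's | 80.0 | 9.0 | 0 |

(scatter of a reading: 0.3 percentage points)

- free catalyst is single-handed; left-handed substrate and right-handed substrate are mirror images of each other, charged as a racemate, each of them at the stated concentration
- an excess is below zero if the other one leads

- which flask leads in excess of left-handed product over right-handed product ("all alike" within 1.5 percentage points) (zeta / gamma / all alike)
- excess of left-handed product over right-handed product at the end, zeta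
- excess of left-handed product over right-handed product at the end, gamma

**What matters.** Monday's and Sunday's runs differ in catalyst and partner. Yet their right-handed product readings, added over the five times of each run, come to 0.200% and 1.20% and differ by 1 point, about the scatter 0.95 points of such a difference, so I could read no effect of those settings and pooled the two runs. Time I set aside, by assumption. Pooled, the left-handed product readings add up to 33.1% and the right-handed ones to 1.40%. Raising the first by 0.95 points moves the excess by 0.22 points, but lowering the second by as much moves it by 5.4 points. So the small sum is the number to know well.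

**Temperature.** The pooled runs at −18 °C read 23.6 as the ratio of the two added readings, and Tuesday's warmer run reads less, 14.6. Both are readings, and the pooled right-handed sum under the first carries a scatter of 0.95 points on its 1.40%. Carrying the logarithm straight along temperature, I expected 28.9 as zeta's selectivity factor, its left-handed over right-handed product, and 12.3 for gamma. Those mean excesses of 93.3% and 84.9%, with zeta ahead.

**The forecast.** The forecast, “Taking the excess as left-handed minus right-handed product, in points of total charge”, differed from mine: gamma leading, with 5.6% for zeta and 20% for gamma.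

**The flasks.** Zeta gave 97.8% and gamma 91.9%, so zeta leads as I reckoned, with both excesses above mine.

    free catalyst + left-handed substrate ⇌ catalyst intermediate A (K = 12.0 M⁻¹, k = 0.458 M⁻¹ s⁻¹, Ea = 49.0 kJ mol⁻¹, ΔH = −57.0 kJ mol⁻¹)
    free catalyst + right-handed substrate ⇌ catalyst intermediate B (K = 23.0 M⁻¹, k = 2.24 M⁻¹ s⁻¹, Ea = 56.0 kJ mol⁻¹, ΔH = 9.00 kJ mol⁻¹)
    partner + catalyst intermediate A → free catalyst + left-handed product (k = 0.208 M⁻¹ s⁻¹, Ea = 44.0 kJ mol⁻¹)
    partner + catalyst intermediate B → free catalyst + right-handed product (k = 0.00307 M⁻¹ s⁻¹, Ea = 52.0 kJ mol⁻¹)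
    partner → decomposed reagent (k = 8.79 × 10⁻⁵ s⁻¹, Ea = 92.0 kJ mol⁻¹)
    2 partner → self-condensation product (k = 0.00152 M⁻¹ s⁻¹, Ea = 66.0 kJ mol⁻¹)
    (constants at 5 °C)

**The end ratios.** Zeta's end ratio of left-handed over right-handed product was 88.7 against my 28.9, and gamma's was 23.7 against my 12.3. At 1.50 h in zeta, partner was used on the path to left-handed product 100 times as fast as on the path to right-handed product.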